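The constants of the suspect steps, substrate + 2 target → 3 target, substrate → target and 2 substrate → homo dimer, are hidden, so what the new flasks do has to be read from the earlier runs.

| setting | alpha | theta | Wednesday's | Saturday's |
|---|---|---|---|---|
| substrate | 0.95 M | 1.4 M | 1.9 M | 1.9 M |
| remark | run made earlier | run made earlier |  |  |
| time |  |  | 4.0 h | 5.0 h |

| run | time / h | substrate / % | target / % |
|---|---|---|---|
| alpha | 1.00 | 98.3 | 3.1 |
| alpha | 2.00 | 96.7 | 4.1 |
| alpha | 3.00 | 95.5 | 4.9 |
| alpha | 4.00 | 91.2 | 8.1 |
| alpha | 5.00 | 90.3 | 9.3 |
| theta | 0.417 | 97.5 | 1.4 |
| theta | 1.33 | 98.8 | 3.3 |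
| theta | 2.00 | 96.6 | 3.4 |
| theta | 3.00 | 94.9 | 4.6 |
| theta | 5.00 | 91.2 | 9.1 |

(standard deviation of a reading: 1 percentage point)

1. which of these there is most of at the end, counted by the substrate in it, Wednesday's (target / substrate)
2. which of these there is most of at the end, counted by the substrate in it, Saturday's (target / substrate)
3. the largest of these amounts at the end, in percent of the substrate charged, Wednesday's
4. the largest of these amounts at the end, in percent of the substrate charged, Saturday's

- in percentages every species weighs as the substrate in it: one homo dimer counts as two
- on the list of suspects stand: substrate + 2 target -> 3 target; substrate -> target; 2 substrate -> homo dimer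

The last readings of the alpha and theta runs, both at 5.00 h, show 90.3 % and 91.2 % substrate. That is a gap of 0.9 percentage points against a scatter of 1 point, although the charge rises from 0.95 M to 1.4 M. Within the scatter, the fractional loss therefore shows no dependence on the charge, and the two readings together give an estimate of one first-order constant, k = 0.0194 h⁻¹.

Wednesday's flask then has D = 0.0777, where D = k·t, with t the time, is the number of first-order lifetimes of substrate that a flask has run, a Damköhler number. Saturday's flask has D = 0.0971.

The substrate left is then reckoned as exp(−D), which is 92.5 % on Wednesday's flask and 90.7 % on Saturday's. This is more than the reckoned 7.48 % of target on Wednesday's flask and more than the reckoned 9.25 % on Saturday's, so this reckoning names substrate for both flasks.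

Is one number enough? At the last alpha reading, substrate and target add up to 99.6 %, so within the scatter no material is missing towards homo dimer. But D carries no term for the suspect step substrate + 2 target → 3 target, which needs target.

The forecast gives substrate for both flasks, 92.5 % on Wednesday's and 90.7 % on Saturday's, in the words “Substrate remains the main species in both runs.”

    substrate + 2 target → 3 target (k = 0.120 M⁻² h⁻¹)
    substrate → target (k = 0.0180 h⁻¹)
    2 substrate → homo dimer (k = 2.60 × 10⁻⁴ M⁻¹ h⁻¹)

Wednesday's flask ends with 92.4 % substrate and 7.21 % target, and Saturday's with 90.4 % and 9.12 %, beside the 92.5 % and 90.7 % of substrate from exp(−D). In Wednesday's flask, substrate → target uses substrate 34 times as fast as substrate + 2 target → 3 target at 1.96 h, but 8.0 times as fast at 4.00 h, a smaller lead. Wednesday's flask read on to 15 h has D = 0.291, for which exp(−D) is 74.8 %, and it holds 58.7 % substrate.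

The earlier runs and the new flask are calculated on assumed constants; noise was put on by code.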